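## Retrosynthetic overview

- Numbering (eremophilane): ring A = C1–C5 + C10, ring B = C5–C10; O on C3, C8, C9; methyls on C4 and C5; isopropylidene on C7. Enabling feature: the chain C3–C4–C5–C10–C9–C8 has the substitution of an o-quinone monoketal (H on C3 and C10, vicinal methyls on C4/C5, vicinal oxygens on C9/C8) and C1–C2 are plain CH2 groups. A 6,6-dimethoxy-3,4-dimethylcyclohexa-2,4-dienone can therefore be the diene (termini C3 and C10) and an ethylene equivalent the dienophile.
- Disconnections, backwards: enol O–CH3 and C3 ester; C3–O/C4–H (hydroboration anti to the angular methyl once C10 is trigonal); isopropylidene (aldol); C5–C6 by anionic oxy-Cope of a 2-vinylbicyclo[2.2.2]oct-5-en-2-ol, which also cuts C3–C8 and relays bridgehead chirality to quaternary C5; C1–C10 and C2–C3 by [4+2].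
- Ring order: arene → bicyclo[2.2.2]octenone (its cyclohexene C10–C1–C2–C3–C4–C5 is the later ring A, closed in the cycloaddition) → ring B by the [3,3] shift.
- Side chain: the (2Z)-acid from but-2-yn-1-ol, angelic acid and CO; attached by esterification, then O-demethylation.

Key step: step 2

Remark: the configuration at C7 of 15 and at C8 of 18 is not controlled; both centres become trigonal again later, so these two compounds are carried as epimer mixtures and drawn without a descriptor there.

## Route

Step 1
Reactants: 1 3,4-dimethylanisole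
Product: 4 2-methoxy-4,5-dimethylphenol, via aryllithium 2 (not isolated), via arylboronate 3 (not isolated)
Conditions: n-BuLi, TMEDA, Et2O, 0 °C → rt; B(OMe)3, −78 °C → rt; AcOH, 30% H2O2, 0 °C → rt
Reagents that add atoms: hydrogen peroxide (OO)
Why: directed ortho-lithiation of the anisole should occur at the open ortho position rather than the one flanked by a methyl group, and borylation followed by oxidative C–B to C–O cleavage then gives the guaiacol.

Step 2
Reactants: 4 2-methoxy-4,5-dimethylphenol; 5 acrolein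
Product: 7 (1R,2S,4S)-8,8-dimethoxy-5,6-dimethyl-7-oxobicyclo[2.2.2]oct-5-ene-2-carbaldehyde (formyl group syn to the C5=C6 bridge), via dienone 6 (not isolated)
Conditions: PhI(OAc)2, MeOH, −10 °C; then acrolein (excess), (5R)-5-benzyl-2,2,3-trimethylimidazolidin-4-one hydrochloride (20 mol %), CH3CN–H2O 19:1, −10 → 4 °C
Reagents that add atoms: methanol (CO)
Why: Proposed new method: the trivalent iodine reagent oxidises the guaiacol and methanol traps the cation at the methoxy-bearing carbon to give the 6,6-dimethoxycyclohexa-2,4-dienone 6 (a well-precedented stage), whose s-cis diene then undergoes a concerted asynchronous [4+2] cycloaddition with the iminium ion formed from acrolein and the chiral imidazolidinone salt; the closest known reactions are the thermal Diels–Alder reactions of such dienones with acrolein, acrylates and vinyl ketones and the imidazolidinone-catalysed Diels–Alder reaction of cyclohexa-1,3-diene with acrolein, but the two have not been combined on this diene class. One ring is closed, the cyclohexene C10–C1–C2–C3–C4=C5 (the future ring A, here one ring of the bicyclo[2.2.2]octenone), by intermolecular suprafacial [4+2] addition across the diene termini C3 and C10. The formyl-bearing carbon should bond to the terminus next to the ketone because the diene HOMO is largest at the terminus remote from the carbonyl, and this regiochemistry is erased anyway when the formyl group is removed. The two bridgehead centres (1R,4S), the only stereo-information that survives, are fixed by which face of the flat dienone is attacked: the benzyl group of the (5R)-catalyst should shield one face of the (E)-iminium ion so that the diene adds to the Re face at the α-carbon, and the endo preference (formyl under the diene) then sets the formyl-bearing carbon as 2S and the bridgeheads with it. The step needs the catalysed addition to outrun both dimerisation of 6 and the uncatalysed racemic cycloaddition; the methyl group on the dienophilic C4=C5 bond of 6 slows dimerisation, and excess acrolein, low temperature and LUMO-lowering iminium activation favour the catalysed path.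

Step 3
Reactants: 7 (1R,2S,4S)-8,8-dimethoxy-5,6-dimethyl-7-oxobicyclo[2.2.2]oct-5-ene-2-carbaldehyde
Product: 8 (1R,4S)-3,3-dimethoxy-5,6-dimethylbicyclo[2.2.2]oct-5-en-2-one
Conditions: RhCl(PPh3)3 (1.1 equiv), toluene, 110 °C
Reagents that add atoms: none
Why: Tsuji–Wilkinson decarbonylation (oxidative addition of monovalent rhodium into the formyl C–H bond, CO extrusion, C–H reductive elimination) should remove the activating formyl group to leave the C1–C2 ethano bridge, erasing the formyl-bearing stereocentre and leaving the bridgeheads untouched.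

Step 4
Reactants: 8 (1R,4S)-3,3-dimethoxy-5,6-dimethylbicyclo[2.2.2]oct-5-en-2-one; 9 vinylmagnesium bromide
Product: 10 (1R,2R,4S)-2-ethenyl-3,3-dimethoxy-5,6-dimethylbicyclo[2.2.2]oct-5-en-2-ol (vinyl syn to the C5=C6 bridge)
Conditions: CeCl3 (anhydrous), CH2=CHMgBr, THF, −78 → 0 °C; aq. NH4Cl
Reagents that add atoms: none
Why: organocerium-mediated 1,2-addition to the non-enolisable ketone should occur from the carbonyl face flanked by the C5=C6 bridge, which has no inward-pointing hydrogens unlike the ethano bridge, placing the vinyl group syn to the ring alkene as the next step requires and setting C2 as R.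

Step 5
Reactants: 10 (1R,2R,4S)-2-ethenyl-3,3-dimethoxy-5,6-dimethylbicyclo[2.2.2]oct-5-en-2-ol
Product: 12 (4aS,8aS)-1,1-dimethoxy-4a,5-dimethyl-3,4,4a,7,8,8a-hexahydronaphthalen-2(1H)-one (cis-fused), via potassium enolate 11 (not isolated)
Conditions: KH, 18-crown-6, THF, 0 °C → rt; aq. NH4Cl
Reagents that add atoms: none
Why: anionic oxy-Cope rearrangement of the potassium alkoxide through the boat transition state enforced by the bicycle should break the C3–C8 bond and form C5–C6 on the alkene face turned towards the keto bridge, transferring the bridgehead configuration to the quaternary C5 (cis-fused decalin, angular methyl as in the target) and leaving the ring A C3=C4 double bond.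

Step 6
Reactants: 12 (4aS,8aS)-1,1-dimethoxy-4a,5-dimethyl-3,4,4a,7,8,8a-hexahydronaphthalen-2(1H)-one; 13 acetone
Product: 15 (4aS,8aS)-3-(2-hydroxypropan-2-yl)-1,1-dimethoxy-4a,5-dimethyl-3,4,4a,7,8,8a-hexahydronaphthalen-2(1H)-one (C3 epimers), via lithium enolate 14 (not isolated)
Conditions: LiN(iPr)2, THF, −78 °C; acetone, −78 °C; AcOH, −78 °C
Reagents that add atoms: none
Why: the ketone can enolise only towards C7 (the other α-carbon is the ketal carbon), so the kinetic lithium enolate should undergo a regiodefined aldol addition to acetone.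

Step 7
Reactants: 15 (4aS,8aS)-3-(2-hydroxypropan-2-yl)-1,1-dimethoxy-4a,5-dimethyl-3,4,4a,7,8,8a-hexahydronaphthalen-2(1H)-one
Product: 16 (4aR)-1-methoxy-4a,5-dimethyl-3-(propan-2-ylidene)-4,4a,7,8-tetrahydronaphthalen-2(3H)-one
Conditions: p-TsOH (10 mol %), toluene, reflux, 5 Å molecular sieves
Reagents that add atoms: none
Why: acid-catalysed dehydration of the tertiary aldol should give the conjugated isopropylidene enone, and acid-catalysed loss of methanol from the α-keto ketal towards C10 the methyl enol ether of the diosphenol, which makes C10 trigonal and so fixes the angular methyl axial on ring A.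

Step 8
Reactants: 16 (4aR)-1-methoxy-4a,5-dimethyl-3-(propan-2-ylidene)-4,4a,7,8-tetrahydronaphthalen-2(3H)-one
Product: 18 (4aR,5R,6R)-1-methoxy-4a,5-dimethyl-3-(propan-2-ylidene)-2,3,4,4a,5,6,7,8-octahydronaphthalene-2,6-diol (C2 epimers), via bis-boryl adduct 17 (not isolated)
Conditions: 9-borabicyclo[3.3.1]nonane (9-BBN, 3 equiv), THF, 0 → 65 °C; then NaBO3·4H2O, H2O, rt
Reagents that add atoms: sodium perborate ([Na+].[Na+].O[B-]1(O)OO[B-](O)(O)OO1)
Why: hydroboration–oxidation of the only trisubstituted alkene should add H and boron syn, with boron on the less substituted C3, from the face anti to the axial angular methyl, setting C3 (R, oxygen trans to both methyls) and C4 (R, methyl cis to the angular methyl) together; the two tetrasubstituted alkenes are inert to this bulky borane, and the dienone carbonyl is reduced 1,2 at the same time and restored in step 9.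

Step 9
Reactants: 18 (4aR,5R,6R)-1-methoxy-4a,5-dimethyl-3-(propan-2-ylidene)-2,3,4,4a,5,6,7,8-octahydronaphthalene-2,6-diol
Product: 19 (4aR,5R,6R)-6-hydroxy-1-methoxy-4a,5-dimethyl-3-(propan-2-ylidene)-4,4a,5,6,7,8-hexahydronaphthalen-2(3H)-one
Conditions: MnO2 (activated, excess), CH2Cl2, rt
Reagents that add atoms: none
Why: MnO2 should oxidise only the doubly allylic C8 carbinol (both epimers converge) and leave the saturated secondary C3 alcohol.

Step 10
Reactants: 20 but-2-yn-1-ol
Product: 22 (2Z)-3-iodobut-2-en-1-ol, via alkenylalanate 21 (not isolated)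
Conditions: NaAlH2(OCH2CH2OCH3)2 (Red-Al), Et2O, 0 °C → rt; I2, THF, −78 °C
Reagents that add atoms: iodine (II)
Why: hydroxyl-directed trans-hydroalumination of the propargylic alcohol places aluminium on C3 cis to the CH2O group in a five-membered alanate, and iodinolysis with retention should give the Z-vinyl iodide.

Step 11
Reactants: 22 (2Z)-3-iodobut-2-en-1-ol; 23 angelic acid ((2Z)-2-methylbut-2-enoic acid)
Product: 24 (2Z)-3-iodobut-2-en-1-yl (2Z)-2-methylbut-2-enoate
Conditions: PPh3, DIAD, THF, 0 °C → rt
Reagents that add atoms: none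
Why: in the Mitsunobu esterification angelic acid reacts as the carboxylate nucleophile at the primary allylic carbon, so its carboxyl group is never activated and the Z geometry should not isomerise to the tiglate.

Step 12
Reactants: 24 (2Z)-3-iodobut-2-en-1-yl (2Z)-2-methylbut-2-enoate
Product: 25 (2Z)-2-methyl-4-{[(2Z)-2-methylbut-2-enoyl]oxy}but-2-enoic acid
Conditions: Pd(OAc)2 (5 mol %), PPh3, CO (1 atm), H2O, Et3N, DMF, 50 °C; then 1 M HCl
Reagents that add atoms: carbon monoxide ([C-]#[O+]); water (O)
Why: palladium-catalysed hydroxycarbonylation (oxidative addition of zerovalent palladium into the vinyl C–I bond with retention, CO insertion, hydrolysis of the acylpalladium) should turn the Z-iodide into the Z-acid, whose acylated γ-oxygen cannot lactonise.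

Step 13
Reactants: 25 (2Z)-2-methyl-4-{[(2Z)-2-methylbut-2-enoyl]oxy}but-2-enoic acid; 19 (4aR,5R,6R)-6-hydroxy-1-methoxy-4a,5-dimethyl-3-(propan-2-ylidene)-4,4a,5,6,7,8-hexahydronaphthalen-2(3H)-one
Product: 27 (1R,2R,8aR)-5-methoxy-1,8a-dimethyl-6-oxo-7-(propan-2-ylidene)-1,2,3,4,6,7,8,8a-octahydronaphthalen-2-yl (2Z)-2-methyl-4-{[(2Z)-2-methylbut-2-enoyl]oxy}but-2-enoate, via mixed anhydride 26 (not isolated)
Conditions: 2,4,6-trichlorobenzoyl chloride, Et3N, toluene, 0 °C → rt; then 19, DMAP, toluene, rt
Reagents that add atoms: none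
Why: Yamaguchi esterification through the hindered mixed anhydride should acylate the equatorial C3 alcohol with retention at C3, and the enol oxygen at C9 is blocked as its methyl ether.

Step 14
Reactants: 27 (1R,2R,8aR)-5-methoxy-1,8a-dimethyl-6-oxo-7-(propan-2-ylidene)-1,2,3,4,6,7,8,8a-octahydronaphthalen-2-yl (2Z)-2-methyl-4-{[(2Z)-2-methylbut-2-enoyl]oxy}but-2-enoate
Product: 28 (1R,2R,8aR)-5-hydroxy-1,8a-dimethyl-6-oxo-7-(propan-2-ylidene)-1,2,3,4,6,7,8,8a-octahydronaphthalen-2-yl (2Z)-2-methyl-4-{[(2Z)-2-methylbut-2-enoyl]oxy}but-2-enoate (CNP0301409.1)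
Conditions: BCl3 (1 M in CH2Cl2, 3 equiv), CH2Cl2, −78 °C; pH 7 buffer
Reagents that add atoms: none
Why: chelation of BCl3 between the C8 carbonyl and the adjacent enol methoxy group should direct chloride to the O-methyl carbon (carbonyl-assisted ether cleavage), freeing the diosphenol at low temperature without touching the three ester linkages or the Z double bonds.

## Compound list

1 | 3,4-dimethylanisole | COc1ccc(C)c(C)c1 | starting material
2 | (2-methoxy-4,5-dimethylphenyl)lithium (formed in the flask) | COc1cc(C)c(C)cc1[Li] | intermediate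
3 | dimethyl (2-methoxy-4,5-dimethylphenyl)boronate (formed in the flask) | COc1cc(C)c(C)cc1B(OC)OC | intermediate
4 | 2-methoxy-4,5-dimethylphenol | COc1cc(C)c(C)cc1O | intermediate
5 | acrolein (prop-2-enal) | C=CC=O | starting material
6 | 6,6-dimethoxy-3,4-dimethylcyclohexa-2,4-dien-1-one (formed in the flask) | O=C1C=C(C)C(C)=CC1(OC)OC | intermediate
7 | (1R,2S,4S)-8,8-dimethoxy-5,6-dimethyl-7-oxobicyclo[2.2.2]oct-5-ene-2-carbaldehyde | O=C1C(OC)(OC)[C@H]2C[C@H](C=O)[C@@H]1C(C)=C2C | intermediate
8 | (1R,4S)-3,3-dimethoxy-5,6-dimethylbicyclo[2.2.2]oct-5-en-2-one | O=C1C(OC)(OC)[C@H]2CC[C@@H]1C(C)=C2C | intermediate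
9 | vinylmagnesium bromide | C=C[Mg]Br | starting material
10 | (1R,2R,4S)-2-ethenyl-3,3-dimethoxy-5,6-dimethylbicyclo[2.2.2]oct-5-en-2-ol | C=C[C@]1(O)C(OC)(OC)[C@H]2CC[C@@H]1C(C)=C2C | intermediate
11 | potassium enolate of 12 (formed in the flask) | [K+].[O-]C1=CC[C@]2(C)C(C)=CCC[C@@H]2C1(OC)OC | intermediate
12 | (4aS,8aS)-1,1-dimethoxy-4a,5-dimethyl-3,4,4a,7,8,8a-hexahydronaphthalen-2(1H)-one | O=C1CC[C@]2(C)C(C)=CCC[C@@H]2C1(OC)OC | intermediate
13 | acetone | CC(C)=O | starting material
14 | lithium enolate of 12 (formed in the flask) | [Li+].[O-]C1=CC[C@]2(C)C(C)=CCC[C@@H]2C1(OC)OC | intermediate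
15 | (4aS,8aS)-3-(2-hydroxypropan-2-yl)-1,1-dimethoxy-4a,5-dimethyl-3,4,4a,7,8,8a-hexahydronaphthalen-2(1H)-one (C3 epimers) | O=C1C(C(C)(C)O)C[C@]2(C)C(C)=CCC[C@@H]2C1(OC)OC | intermediate
16 | (4aR)-1-methoxy-4a,5-dimethyl-3-(propan-2-ylidene)-4,4a,7,8-tetrahydronaphthalen-2(3H)-one | COC1=C2CCC=C(C)[C@@]2(C)CC(=C(C)C)C1=O | intermediate
17 | C6-(9-borabicyclo[3.3.1]nonan-9-yl), C2-O-(9-borabicyclo[3.3.1]nonan-9-yl) adduct of 16 (formed in the flask) | COC1=C2CC[C@@H](B3C4CCCC3CCC4)[C@H](C)[C@@]2(C)CC(=C(C)C)C1OB1C2CCCC1CCC2 | intermediate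
18 | (4aR,5R,6R)-1-methoxy-4a,5-dimethyl-3-(propan-2-ylidene)-2,3,4,4a,5,6,7,8-octahydronaphthalene-2,6-diol (C2 epimers) | COC1=C2CC[C@@H](O)[C@H](C)[C@@]2(C)CC(=C(C)C)C1O | intermediate
19 | (4aR,5R,6R)-6-hydroxy-1-methoxy-4a,5-dimethyl-3-(propan-2-ylidene)-4,4a,5,6,7,8-hexahydronaphthalen-2(3H)-one | COC1=C2CC[C@@H](O)[C@H](C)[C@@]2(C)CC(=C(C)C)C1=O | intermediate
20 | but-2-yn-1-ol | CC#CCO | starting material
21 | sodium 2,2-bis(2-methoxyethoxy)-3-methyl-2,5-dihydro-1,2-oxaaluminol-2-uide (formed in the flask) | [Na+].CC1=CCO[Al-]1(OCCOC)OCCOC | intermediate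
22 | (2Z)-3-iodobut-2-en-1-ol | C/C(I)=C/CO | intermediate
23 | angelic acid, (2Z)-2-methylbut-2-enoic acid | C/C=C(/C)C(=O)O | starting material
24 | (2Z)-3-iodobut-2-en-1-yl (2Z)-2-methylbut-2-enoate | C/C=C(/C)C(=O)OC/C=C(/C)I | intermediate
25 | (2Z)-2-methyl-4-{[(2Z)-2-methylbut-2-enoyl]oxy}but-2-enoic acid | C/C=C(/C)C(=O)OC/C=C(/C)C(=O)O | intermediate
26 | mixed anhydride of 25 and 2,4,6-trichlorobenzoic acid (formed in the flask) | C/C=C(/C)C(=O)OC/C=C(/C)C(=O)OC(=O)c1c(Cl)cc(Cl)cc1Cl | intermediate
27 | (1R,2R,8aR)-5-methoxy-1,8a-dimethyl-6-oxo-7-(propan-2-ylidene)-1,2,3,4,6,7,8,8a-octahydronaphthalen-2-yl (2Z)-2-methyl-4-{[(2Z)-2-methylbut-2-enoyl]oxy}but-2-enoate | C/C=C(/C)C(=O)OC/C=C(/C)C(=O)O[C@@H]1CCC2=C(OC)C(=O)C(=C(C)C)C[C@]2(C)[C@H]1C | intermediate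
28 | (1R,2R,8aR)-5-hydroxy-1,8a-dimethyl-6-oxo-7-(propan-2-ylidene)-1,2,3,4,6,7,8,8a-octahydronaphthalen-2-yl (2Z)-2-methyl-4-{[(2Z)-2-methylbut-2-enoyl]oxy}but-2-enoate | C/C=C(/C)C(=O)OC/C=C(/C)C(=O)O[C@@H]1CCC2=C(O)C(=O)C(=C(C)C)C[C@]2(C)[C@H]1C | target

## Step count and risks

Total step count: 14. Longest linear sequence: 11 steps (steps 1–9, 13, 14).

Steps most likely to fail:

1. Step 2 (Proposed new method). What may go wrong: dimerisation of the dienone and the uncatalysed racemic cycloaddition compete with the iminium-catalysed pathway, or the amine catalyst is oxidised by residual iodine reagent, so that conversion and enantiopurity are lost. Fallback, from 4 back to 8, by known chemistry: 4 is oxidised with PhI(OAc)2 in MeOH in the presence of excess commercial (3R)-4,4-dimethyl-2-oxooxolan-3-yl prop-2-enoate, the known thermal cycloaddition of these dienones with acrylates. The two facial adducts are now diastereomers and are separated by chromatography or crystallisation to give (3R)-4,4-dimethyl-2-oxooxolan-3-yl (1R,2S,4S)-8,8-dimethoxy-5,6-dimethyl-7-oxobicyclo[2.2.2]oct-5-ene-2-carboxylate F1. LiOH in THF–H2O then gives (1R,2S,4S)-8,8-dimethoxy-5,6-dimethyl-7-oxobicyclo[2.2.2]oct-5-ene-2-carboxylic acid F2. This is converted with N-hydroxypyridine-2-thione and DCC into its 2-sulfanylidenepyridin-1(2H)-yl ester F3, and Barton reductive decarboxylation (visible light, t-BuSH, benzene) should give 8.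

2. Step 7. What may go wrong: incomplete loss of methanol or hydrolysis of the ketal to the free diosphenol by the water released, and acid-induced cationic migration of the ring A double bond or of the angular methyl. Fallback, from 15 back to 16, splitting the step into two aprotic operations: MsCl, Et3N, CH2Cl2 then DBU should dehydrate 15 by an E1cB path to (4aS,8aS)-1,1-dimethoxy-4a,5-dimethyl-3-(propan-2-ylidene)-3,4,4a,7,8,8a-hexahydronaphthalen-2(1H)-one F4. TMSOTf and iPr2NEt in CH2Cl2 at −20 °C (the known conversion of dimethyl ketals into methyl enol ethers) should then give 16.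

3. Step 8. What may go wrong: the bulky borane adds too slowly to the hindered trisubstituted alkene, or complexation and over-reduction at the dienone consume the material. Fallback, from 16 back to 19 (18 and step 9 are bypassed), replacing hydroboration by epoxide chemistry: mCPBA with NaHCO3 in CH2Cl2 should epoxidise the only electron-rich isolated alkene anti to the angular methyl to give (4aS,5S,6R)-5,6-epoxy-1-methoxy-4a,5-dimethyl-3-(propan-2-ylidene)-4,4a,5,6,7,8-hexahydronaphthalen-2(3H)-one F5. Cp2TiCl (trivalent titanium, made in the flask from Cp2TiCl2 and Mn powder) should open it at the tertiary carbon and eliminate towards the methyl group to give (4aR,6R)-6-hydroxy-1-methoxy-4a-methyl-5-methylidene-3-(propan-2-ylidene)-4,4a,5,6,7,8-hexahydronaphthalen-2(3H)-one F6. Hydroxyl-directed hydrogenation with [Ir(cod)(PCy3)(py)]PF6 and H2 in CH2Cl2 should then deliver hydrogen to C4 on the face of the C3 hydroxyl and give 19.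

Further compounds
F1 | step 2 | (3R)-4,4-dimethyl-2-oxooxolan-3-yl (1R,2S,4S)-8,8-dimethoxy-5,6-dimethyl-7-oxobicyclo[2.2.2]oct-5-ene-2-carboxylate | O=C1C(OC)(OC)[C@H]2C[C@H](C(=O)O[C@H]3C(=O)OCC3(C)C)[C@@H]1C(C)=C2C
F2 | step 2 | (1R,2S,4S)-8,8-dimethoxy-5,6-dimethyl-7-oxobicyclo[2.2.2]oct-5-ene-2-carboxylic acid | O=C1C(OC)(OC)[C@H]2C[C@H](C(=O)O)[C@@H]1C(C)=C2C
F3 | step 2 | 2-sulfanylidenepyridin-1(2H)-yl (1R,2S,4S)-8,8-dimethoxy-5,6-dimethyl-7-oxobicyclo[2.2.2]oct-5-ene-2-carboxylate | O=C1C(OC)(OC)[C@H]2C[C@H](C(=O)ON3C=CC=CC3=S)[C@@H]1C(C)=C2C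
F4 | step 7 | (4aS,8aS)-1,1-dimethoxy-4a,5-dimethyl-3-(propan-2-ylidene)-3,4,4a,7,8,8a-hexahydronaphthalen-2(1H)-one | O=C1C(=C(C)C)C[C@]2(C)C(C)=CCC[C@@H]2C1(OC)OC
F5 | step 8 | (4aS,5S,6R)-5,6-epoxy-1-methoxy-4a,5-dimethyl-3-(propan-2-ylidene)-4,4a,5,6,7,8-hexahydronaphthalen-2(3H)-one | COC1=C2CC[C@H]3O[C@@]3(C)[C@@]2(C)CC(=C(C)C)C1=O
F6 | step 8 | (4aR,6R)-6-hydroxy-1-methoxy-4a-methyl-5-methylidene-3-(propan-2-ylidene)-4,4a,5,6,7,8-hexahydronaphthalen-2(3H)-one | COC1=C2CC[C@@H](O)C(=C)[C@@]2(C)CC(=C(C)C)C1=O
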